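**Plan**

- Cuts: first the two C6–O bonds of the peroxyketal (C6–O1 and C6–OMe), which opens the 1,2-dioxane to an acyclic (S)-3-peroxy-6-oxo ester. Then C3–OO (sulfonate displacement), C6–C7 (Grignard addition), C4–C5 (allylation) and C11–C12 (Sonogashira coupling).
- Enabling feature: in the ring O1–O2–C3–C4–C5–C6, C6 is a peroxyketal carbon that ionises reversibly. Its OMe is cis to the C3 CH2CO2Me arm, which is the chair with axial (anomeric) OMe and equatorial chain and arm, so C3 alone can fix C6 by equilibration.
- Chain assembly: dec-9-enal, iodoform and 5-chloropentyne give the C7–C22 dienyne chloride. (S)-Butane-1,2,4-triol supplies C1–C4, allyl supplies C5–C6, and the Grignard reagent of the chloride joins C7 to C6.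
- Masking: C6 (future ketone) and C1 (future ester) stay as silyl ethers while the C3 mesylate is displaced by the protected hydroperoxide. Both are then oxidised, and the only ring closes in the last step.
- Stereochemistry: C3 comes from the triol, is retained up to the (R)-carbinol and is inverted once to the (S)-peroxide. C6 is set thermodynamically from C3. The E-alkene comes from the Takai olefination and is retained in the coupling.

Key step: step 19

Remark and assumption: C1–C22 number the docosadienynoate chain (C1 is the ester carbon), and C3 and C6 are also ring positions 3 and 6. The C6 carbinol made in step 9 is carried as an epimer mixture, left undefined in the SMILES, because step 16 erases it.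

**Step 1**
Reactants: 1 dec-9-en-1-ol
Product: 2 dec-9-enal
Conditions: TEMPO (cat.), PhI(OAc)2, CH2Cl2, rt
Reagents that add atoms: none
Why: Oxoammonium-mediated (TEMPO) alcohol oxidation stops at the aldehyde in anhydrous CH2Cl2 and leaves the terminal alkene alone.

**Step 2**
Reactants: 2 dec-9-enal
Product: 3 (1E)-1-iodoundeca-1,10-diene
Conditions: CrCl2, CHI3, THF-dioxane, 0 °C
Reagents that add atoms: iodoform, IC(I)I
Why: Takai olefination, in which the geminal dichromium reagent adds to the aldehyde and eliminates preferentially to the E-iodoalkene (C12=C13), the dioxane co-solvent reinforcing this preference and the isolated alkene being inert to divalent chromium.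

**Step 3**
Reactants: 3 (1E)-1-iodoundeca-1,10-diene; 4 5-chloropent-1-yne
Product: 5 (10E)-16-chlorohexadeca-1,10-dien-12-yne
Conditions: Pd(PPh3)2Cl2 (cat.), CuI (cat.), Et3N, THF, rt
Reagents that add atoms: 5-chloropent-1-yne 4, C#CCCCCl
Why: Sonogashira coupling forms C11–C12 with retention of the E geometry, and the primary alkyl chloride does not add oxidatively to zerovalent palladium at room temperature.

**Step 4**
Reactants: 6 2,3-dimethylbut-2-ene; 7 methanol
Product: 9 2-methoxypropan-2-yl hydroperoxide, via acetone O-oxide 8 (not isolated)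
Conditions: O3, MeOH-CH2Cl2, -78 °C
Reagents that add atoms: ozone, [O-][O+]=O; methanol 7, CO
Why: Criegee ozonolysis in a participating solvent, where the symmetric alkene can give only acetone and carbonyl oxide 8, which methanol traps as the alpha-methoxy hydroperoxide.

**Step 5**
Reactants: 10 (S)-butane-1,2,4-triol
Product: 11 [(2S,4S)-2-(4-methoxyphenyl)-1,3-dioxan-4-yl]methanol
Conditions: 4-MeOC6H4CH(OMe)2, CSA (cat.), CH2Cl2, rt
Reagents that add atoms: 4-methoxybenzaldehyde dimethyl acetal, COC(OC)c1ccc(OC)cc1
Why: Acid-catalysed transacetalisation under thermodynamic control prefers the six-membered 1,3-dioxane across the C1 and C3 oxygens with aryl and CH2OH equatorial, so the triol stereocentre is untouched, the acetal centre follows from it and only the C4 hydroxyl stays free.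

**Step 6**
Reactants: 11 [(2S,4S)-2-(4-methoxyphenyl)-1,3-dioxan-4-yl]methanol
Product: 12 (2S,4S)-4-(iodomethyl)-2-(4-methoxyphenyl)-1,3-dioxane
Conditions: I2, PPh3, imidazole, THF, 0 °C to rt
Reagents that add atoms: iodine, II
Why: Appel-type (Garegg-Samuelsson) iodination replaces the primary hydroxyl by SN2 at C4 under nearly neutral conditions that spare the acetal and the neighbouring stereocentre.

**Step 7**
Reactants: 12 (2S,4S)-4-(iodomethyl)-2-(4-methoxyphenyl)-1,3-dioxane; 13 allylmagnesium bromide
Product: 14 (2S,4R)-4-(but-3-en-1-yl)-2-(4-methoxyphenyl)-1,3-dioxane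
Conditions: allylMgBr, CuI (cat.), THF, -20 °C to rt
Reagents that add atoms: allylmagnesium bromide 13, C=CC[Mg]Br
Why: Copper-catalysed cross-coupling of a Grignard reagent with a primary alkyl iodide forms C4–C5 without touching C3, whose descriptor changes from S to R only because the CIP ranking changes.

**Step 8**
Reactants: 14 (2S,4R)-4-(but-3-en-1-yl)-2-(4-methoxyphenyl)-1,3-dioxane
Product: 16 3-[(2S,4R)-2-(4-methoxyphenyl)-1,3-dioxan-4-yl]propanal, via diol 15 (not isolated)
Conditions: OsO4 (cat.), NaIO4, 2,6-lutidine, dioxane-H2O, rt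
Reagents that add atoms: sodium periodate, [Na+].[O-]I(=O)(=O)=O
Why: Lemieux-Johnson cleavage (catalytic dihydroxylation, then periodate glycol cleavage) turns the terminal alkene into the C6 aldehyde, with 2,6-lutidine keeping the medium neutral for the acetal and without the acetal C–H oxidation that ozone can cause.

**Step 9**
Reactants: 5 (10E)-16-chlorohexadeca-1,10-dien-12-yne; 16 3-[(2S,4R)-2-(4-methoxyphenyl)-1,3-dioxan-4-yl]propanal
Product: 18 (9E)-1-[(2S,4R)-2-(4-methoxyphenyl)-1,3-dioxan-4-yl]nonadeca-9,18-dien-7-yn-3-ol (C6 epimers), via Grignard reagent 17 (not isolated)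
Conditions: 5, Mg turnings, THF, reflux; then 16, THF, -78 to 0 °C; H2O
Reagents that add atoms: none
Why: Grignard formation from the primary chloride (a 4-pentynyl-type organomagnesium has no favourable cyclisation mode) and 1,2-addition to the aldehyde form C6–C7, and the new carbinol centre needs no control because it later becomes the ketone.

**Step 10**
Reactants: 18 C6 carbinol
Product: 19 tert-butyldimethylsilyl ether of 18 at the C6 oxygen
Conditions: TBSCl, imidazole, DMF, rt
Reagents that add atoms: tert-butyldimethylsilyl chloride, CC(C)(C)[Si](C)(C)Cl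
Why: Imidazole-promoted silylation masks the future ketone as a base-stable ether that cannot enolise.

**Step 11**
Reactants: 19 C6 silyl ether acetal
Product: 20 (3R,12E)-6-[(tert-butyldimethylsilyl)oxy]docosa-12,21-dien-10-yne-1,3-diol
Conditions: AcOH-THF-H2O, rt
Reagents that add atoms: none
Why: Acid hydrolysis of the electron-rich 4-methoxybenzylidene acetal is much faster than cleavage of a secondary TBS ether, so only the C1/C3 diol is freed and C3 keeps its configuration.

**Step 12**
Reactants: 20 1,3-diol
Product: 21 (3R,12E)-1,6-bis[(tert-butyldimethylsilyl)oxy]docosa-12,21-dien-10-yn-3-ol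
Conditions: TBSCl (1 equiv), imidazole, CH2Cl2, -10 °C
Reagents that add atoms: tert-butyldimethylsilyl chloride, CC(C)(C)[Si](C)(C)Cl
Why: Sterically controlled monosilylation, since the primary C1 hydroxyl reacts far faster than the secondary C3 hydroxyl with one equivalent of TBSCl in the cold.

**Step 13**
Reactants: 21 (3R)-carbinol
Product: 22 (3R,12E)-1,6-bis[(tert-butyldimethylsilyl)oxy]docosa-12,21-dien-10-yn-3-yl methanesulfonate
Conditions: MsCl, Et3N, CH2Cl2, 0 °C
Reagents that add atoms: methanesulfonyl chloride, CS(=O)(=O)Cl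
Why: O-Sulfonylation activates the C3 oxygen as a leaving group without breaking the C3–O bond, so the R configuration is retained.

**Step 14**
Reactants: 22 (3R)-mesylate; 9 2-methoxypropan-2-yl hydroperoxide
Product: 23 (3S,12E)-1,6-bis[(tert-butyldimethylsilyl)oxy]-3-[(2-methoxypropan-2-yl)peroxy]docosa-12,21-dien-10-yne
Conditions: 9 (excess), CsOH·H2O, DMF, 0 °C to rt
Reagents that add atoms: 2-methoxypropan-2-yl hydroperoxide 9, COC(C)(C)OO
Why: SN2 alkylation of a hydroperoxide anion by a secondary sulfonate, in which the alpha-effect cesium peroxide attacks C3 from the rear and inverts it from R to S, while the alcohol oxidation level at C1 and C6 removes every acidic C–H that could cause E1cB loss of mesylate or cyclopropane closure.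

**Step 15**
Reactants: 23 bis-silyl peroxyketal
Product: 24 (3S,12E)-3-[(2-methoxypropan-2-yl)peroxy]docosa-12,21-dien-10-yne-1,6-diol
Conditions: TBAF, THF, 0 °C to rt
Reagents that add atoms: none
Why: Fluoride-induced desilylation cleaves both Si–O bonds, and a dialkyl-type peroxide whose alpha C–H is not activated by a carbonyl group tolerates TBAF.

**Step 16**
Reactants: 24 1,6-diol
Product: 25 (3S,12E)-3-[(2-methoxypropan-2-yl)peroxy]-6-oxodocosa-12,21-dien-10-ynal
Conditions: Dess-Martin periodinane, NaHCO3, CH2Cl2, 0 °C to rt; used crude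
Reagents that add atoms: none
Why: Dess-Martin oxidation takes both carbinols to the carbonyl level in a buffered, non-aqueous medium that leaves the O–O bond, the acid-labile peroxyketal and the dienyne alone, and the C6 epimers converge here.

**Step 17**
Reactants: 25 keto aldehyde
Product: 26 (3S,12E)-3-[(2-methoxypropan-2-yl)peroxy]-6-oxodocosa-12,21-dien-10-ynoic acid
Conditions: NaClO2, NaH2PO4, 2-methylbut-2-ene, t-BuOH-H2O, 0 °C
Reagents that add atoms: sodium chlorite, [Na+].[O-]Cl=O
Why: Pinnick oxidation converts only the aldehyde, the cold phosphate buffer is too weakly acidic to unmask the peroxyketal quickly, and the excess of 2-methylbut-2-ene intercepts hypochlorous acid before it reaches the chain alkenes.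

**Step 18**
Reactants: 26 keto acid
Product: 27 methyl (3S,12E)-3-[(2-methoxypropan-2-yl)peroxy]-6-oxodocosa-12,21-dien-10-ynoate
Conditions: TMSCHN2, toluene-MeOH, 0 °C
Reagents that add atoms: (trimethylsilyl)diazomethane, C[Si](C)(C)C=[N+]=[N-]
Why: Diazoalkane esterification starts with proton transfer from the acid and needs no base, so beta-elimination of the C3 peroxide is avoided.

**Step 19**
Reactants: 27 methyl (3S,12E)-3-[(2-methoxypropan-2-yl)peroxy]-6-oxodocosa-12,21-dien-10-ynoate; 7 methanol
Product: 31 methyl 2-[(3S,6R)-6-[(6E)-hexadeca-6,15-dien-4-yn-1-yl]-6-methoxy-1,2-dioxan-3-yl]acetate, via hydroperoxy ketone 28 (not isolated), via dioxanol 29 (not isolated), via peroxycarbenium ion 30 (not isolated)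
Conditions: TsOH·H2O (cat.), MeOH, rt; NaHCO3 quench
Reagents that add atoms: methanol 7, CO
Why: The acid strips the 2-methoxyprop-2-yl group and frees hydroperoxide 28, whose terminal oxygen adds to the C6 carbonyl in a 6-exo-trig closure to give dioxanol 29. Protonation and loss of water then give the cyclic peroxycarbenium ion 30, which methanol captures at C6, so C6–O1 and C6–OMe are the two new bonds and the 1,2-dioxane is the one new ring. The closest known reaction type is the acid-catalysed cyclisation of gamma-hydroperoxy ketones to 1,2-dioxan-3-ols followed by their ketalisation with an alcohol. C3 takes no part and stays S, whereas addition, ionisation and capture at C6 are all reversible, so the new C6 centre is set thermodynamically by C3: the chair with axial OMe (anomeric interaction with O1) and equatorial arm and chain, which is the (3S,6R) cis isomer, is the energy minimum. The step needs only diastereoselection at C6 and reaction at the ketone, and the 1,4 spacing of OOH and C=O makes the six-membered ring the only unstrained closure. A catalytic Brønsted acid at room temperature touches neither the enyne, the terminal alkene nor the methyl ester.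

**Compound list**

1 | dec-9-en-1-ol | C=CCCCCCCCCO | starting material
2 | dec-9-enal | C=CCCCCCCCC=O | intermediate
3 | (1E)-1-iodoundeca-1,10-diene | C=CCCCCCCC/C=C/I | intermediate
4 | 5-chloropent-1-yne | C#CCCCCl | starting material
5 | (10E)-16-chlorohexadeca-1,10-dien-12-yne | C=CCCCCCCC/C=C/C#CCCCCl | intermediate
6 | 2,3-dimethylbut-2-ene | CC(C)=C(C)C | starting material
7 | methanol | CO | starting material
8 | acetone O-oxide | CC(C)=[O+][O-] | intermediate
9 | 2-methoxypropan-2-yl hydroperoxide | COC(C)(C)OO | intermediate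
10 | (S)-butane-1,2,4-triol | OCC[C@H](O)CO | starting material
11 | [(2S,4S)-2-(4-methoxyphenyl)-1,3-dioxan-4-yl]methanol | OC[C@@H]1CCO[C@H](c2ccc(OC)cc2)O1 | intermediate
12 | (2S,4S)-4-(iodomethyl)-2-(4-methoxyphenyl)-1,3-dioxane | IC[C@@H]1CCO[C@H](c2ccc(OC)cc2)O1 | intermediate
13 | allylmagnesium bromide | C=CC[Mg]Br | starting material
14 | (2S,4R)-4-(but-3-en-1-yl)-2-(4-methoxyphenyl)-1,3-dioxane | C=CCC[C@@H]1CCO[C@H](c2ccc(OC)cc2)O1 | intermediate
15 | 4-[(2S,4R)-2-(4-methoxyphenyl)-1,3-dioxan-4-yl]butane-1,2-diol | OCC(O)CC[C@@H]1CCO[C@H](c2ccc(OC)cc2)O1 | intermediate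
16 | 3-[(2S,4R)-2-(4-methoxyphenyl)-1,3-dioxan-4-yl]propanal | O=CCC[C@@H]1CCO[C@H](c2ccc(OC)cc2)O1 | intermediate
17 | [(6E)-hexadeca-6,15-dien-4-yn-1-yl]magnesium chloride | C=CCCCCCCC/C=C/C#CCCC[Mg]Cl | intermediate
18 | (9E)-1-[(2S,4R)-2-(4-methoxyphenyl)-1,3-dioxan-4-yl]nonadeca-9,18-dien-7-yn-3-ol, C6 epimers | C=CCCCCCCC/C=C/C#CCCCC(O)CC[C@@H]1CCO[C@H](c2ccc(OC)cc2)O1 | intermediate
19 | C6 tert-butyldimethylsilyl ether of 18 | C=CCCCCCCC/C=C/C#CCCCC(O[Si](C)(C)C(C)(C)C)CC[C@@H]1CCO[C@H](c2ccc(OC)cc2)O1 | intermediate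
20 | (3R,12E)-6-[(tert-butyldimethylsilyl)oxy]docosa-12,21-dien-10-yne-1,3-diol | C=CCCCCCCC/C=C/C#CCCCC(O[Si](C)(C)C(C)(C)C)CC[C@@H](O)CCO | intermediate
21 | (3R,12E)-1,6-bis[(tert-butyldimethylsilyl)oxy]docosa-12,21-dien-10-yn-3-ol | C=CCCCCCCC/C=C/C#CCCCC(O[Si](C)(C)C(C)(C)C)CC[C@@H](O)CCO[Si](C)(C)C(C)(C)C | intermediate
22 | (3R,12E)-1,6-bis[(tert-butyldimethylsilyl)oxy]docosa-12,21-dien-10-yn-3-yl methanesulfonate | C=CCCCCCCC/C=C/C#CCCCC(O[Si](C)(C)C(C)(C)C)CC[C@@H](OS(C)(=O)=O)CCO[Si](C)(C)C(C)(C)C | intermediate
23 | (3S,12E)-1,6-bis[(tert-butyldimethylsilyl)oxy]-3-[(2-methoxypropan-2-yl)peroxy]docosa-12,21-dien-10-yne | C=CCCCCCCC/C=C/C#CCCCC(O[Si](C)(C)C(C)(C)C)CC[C@H](OOC(C)(C)OC)CCO[Si](C)(C)C(C)(C)C | intermediate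
24 | (3S,12E)-3-[(2-methoxypropan-2-yl)peroxy]docosa-12,21-dien-10-yne-1,6-diol | C=CCCCCCCC/C=C/C#CCCCC(O)CC[C@H](OOC(C)(C)OC)CCO | intermediate
25 | (3S,12E)-3-[(2-methoxypropan-2-yl)peroxy]-6-oxodocosa-12,21-dien-10-ynal | C=CCCCCCCC/C=C/C#CCCCC(=O)CC[C@H](OOC(C)(C)OC)CC=O | intermediate
26 | (3S,12E)-3-[(2-methoxypropan-2-yl)peroxy]-6-oxodocosa-12,21-dien-10-ynoic acid | C=CCCCCCCC/C=C/C#CCCCC(=O)CC[C@H](OOC(C)(C)OC)CC(=O)O | intermediate
27 | methyl (3S,12E)-3-[(2-methoxypropan-2-yl)peroxy]-6-oxodocosa-12,21-dien-10-ynoate | C=CCCCCCCC/C=C/C#CCCCC(=O)CC[C@@H](CC(=O)OC)OOC(C)(C)OC | intermediate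
28 | methyl (3S,12E)-3-hydroperoxy-6-oxodocosa-12,21-dien-10-ynoate | C=CCCCCCCC/C=C/C#CCCCC(=O)CC[C@@H](CC(=O)OC)OO | intermediate
29 | methyl 2-[(3S)-6-[(6E)-hexadeca-6,15-dien-4-yn-1-yl]-6-hydroxy-1,2-dioxan-3-yl]acetate, C6 epimers | C=CCCCCCCC/C=C/C#CCCCC1(O)CC[C@@H](CC(=O)OC)OO1 | intermediate
30 | (S)-configured cyclic peroxycarbenium ion, C6=O1(+) | C=CCCCCCCC/C=C/C#CCCCC1CC[C@@H](CC(=O)OC)O[O+]=1 | intermediate
31 | methyl 2-[(3S,6R)-6-[(6E)-hexadeca-6,15-dien-4-yn-1-yl]-6-methoxy-1,2-dioxan-3-yl]acetate | C=CCCCCCCC/C=C/C#CCCC[C@]1(OC)CC[C@@H](CC(=O)OC)OO1 | target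

Total step count: 19. Longest linear sequence: 15 steps (steps 5–19, from 10 to 31).

**Steps most likely to fail**

**Step 14.** Substitution by the bulky peroxide anion may be slow. E2 elimination of the secondary mesylate towards C2 or C4 could then win, or basic loss of the C6 silyl group could be followed by tetrahydrofuran closure onto C3.

Fallback: the route sets out from 22 and changes the nucleophile to the small hydroperoxide anion (H2O2, KOH, MeOH-THF, 0 °C to rt). This classical perhydrolysis of a secondary sulfonate also proceeds with inversion and should give (3S,12E)-1,6-bis[(tert-butyldimethylsilyl)oxy]docosa-12,21-dien-10-yn-3-yl hydroperoxide F1. Addition of its OOH group to 2-methoxypropene (PPTS cat., CH2Cl2, 0 °C) comes back to the route at 23.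

**Step 16.** The beta-peroxy aldehyde may lose the C3 peroxide by E1cB elimination on handling. Acetic acid released by the oxidant may also strip the peroxyketal.

Fallback: the route sets out from 24 and never lets the aldehyde accumulate.
- TEMPO (cat.)/PhI(OAc)2 in MeCN-pH 7 phosphate buffer oxidises only the primary alcohol, through the aldehyde hydrate, to (3S,12E)-6-hydroxy-3-[(2-methoxypropan-2-yl)peroxy]docosa-12,21-dien-10-ynoic acid F2.
- TMSCHN2 in toluene-MeOH gives methyl (3S,12E)-6-hydroxy-3-[(2-methoxypropan-2-yl)peroxy]docosa-12,21-dien-10-ynoate F3.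
- Buffered Dess-Martin oxidation of the remaining C6 carbinol comes back to the route at 27.

**Step 19.** Equilibration may stay incomplete, leaving the 6-epimer or an open-chain dimethyl ketal hydroperoxide in the mixture. Long acid exposure may also trigger heterolytic O–O fragmentation. Any separated 6-epimer can simply be resubmitted to the same conditions.

Fallback: the same two bonds are formed in stages, setting out from 27.
- AcOH-THF-H2O unmasks the hydroperoxide, and dioxanol 29 is isolated.
- Ac2O, pyridine and DMAP (cat.) convert it into methyl 2-[(3S)-6-acetoxy-6-[(6E)-hexadeca-6,15-dien-4-yn-1-yl]-1,2-dioxan-3-yl]acetate F4.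
- TMSOTf (cat.) with MeOSiMe3 in CH2Cl2 at -78 °C ionises F4 to the same peroxycarbenium ion, which is captured by stereoelectronically favoured axial attack. This comes back to the route at 31.

**Further compounds**

F1 | step 14 | (3S,12E)-1,6-bis[(tert-butyldimethylsilyl)oxy]docosa-12,21-dien-10-yn-3-yl hydroperoxide | C=CCCCCCCC/C=C/C#CCCCC(O[Si](C)(C)C(C)(C)C)CC[C@H](OO)CCO[Si](C)(C)C(C)(C)C
F2 | step 16 | (3S,12E)-6-hydroxy-3-[(2-methoxypropan-2-yl)peroxy]docosa-12,21-dien-10-ynoic acid | C=CCCCCCCC/C=C/C#CCCCC(O)CC[C@H](OOC(C)(C)OC)CC(=O)O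
F3 | step 16 | methyl (3S,12E)-6-hydroxy-3-[(2-methoxypropan-2-yl)peroxy]docosa-12,21-dien-10-ynoate | C=CCCCCCCC/C=C/C#CCCCC(O)CC[C@H](OOC(C)(C)OC)CC(=O)OC
F4 | step 19 | methyl 2-[(3S)-6-acetoxy-6-[(6E)-hexadeca-6,15-dien-4-yn-1-yl]-1,2-dioxan-3-yl]acetate | C=CCCCCCCC/C=C/C#CCCCC1(OC(C)=O)CC[C@@H](CC(=O)OC)OO1
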